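**Retrosynthetic overview**
1. Ring order: the tetrahydrofuran is made first, the central benzene ring second, and the dihydrofuran ring (O1'–C2') last, by quinone methide closure onto the C7a' phenol after the C4' oxygen has been methylated.
2. The strategy rests on the central benzene ring C3a'–C4'–C5'–C6'–C7'–C7a': C3a' (bearing C3') lies between the two oxygenated carbons C4' and C7a', and the CH2 link sits on C6', meta to both (a 2,5-dialkylresorcinol). It is cut at C4'–C3a', C7a'–C7' and C4'–C5' into cyclobutenone 19 (C4'–C7' plus the complete tetrahydrofuran) and siloxyalkyne 33 (C3a', C7a', O1', C3', C2' and the guaiacyl ring).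
3. Cyclobutenone 19 comes from dichloroketene [2+2] addition to 4-propargyl tetrahydrofuran 16; the tetrahydrofuran comes from a trans lactone aldol, reduction and benzylic cycloetherification; lactone 11 comes from an Evans propargylation.
4. Siloxyalkyne 33 comes from an Evans crotonyl-imide aldol with silylated vanillin (sets C3'), then vinyl to aldehyde to alkyne, acetylide oxidation and O-silylation.

Key step: step 20

Abbreviations: TIPS = Si(i-Pr)3, TBS = SiMe2t-Bu; the oxolane (tetrahydrofuran) keeps the locants O1, C2 (aryl), C3 (CH2O), C4 (CH2 link), C5 in every intermediate; primed locants are those of the benzofuran.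

Remark: 13, 14, 28, 35 and 41 are carried as mixtures at the one stereo-element left open in their SMILES; each of these elements is erased or re-set downstream.

**Step 1**
Reactants: 1 isovanillin
Product: 2 4-methoxy-3-(triisopropylsilyloxy)benzaldehyde
Conditions: TIPSCl, imidazole, DMF, rt
Reagents that add atoms: chlorotriisopropylsilane CC(C)[Si](Cl)(C(C)C)C(C)C
Why: Standard phenol silylation; the TIPS aryl ether is chosen because it should survive the amide bases, hydrides, zinc/acid and carbonate used before the final fluoride step.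

**Step 2**
Reactants: 3 (S)-4-benzyloxazolidin-2-one, 4 4-tert-butoxy-4-oxobutanoic acid
Product: 6 tert-butyl 4-[(4S)-4-benzyl-2-oxooxazolidin-3-yl]-4-oxobutanoate, via mixed pivalic anhydride 5 (not isolated)
Conditions: t-BuCOCl, Et3N, THF, −20 °C; then LiCl, 3, −20 °C to rt
Reagents that add atoms: none
Why: Mixed-anhydride N-acylation of the oxazolidinone under LiCl/Et3N activation is the routine base-mild way to Evans imides and leaves the tert-butyl ester alone.

**Step 3**
Reactants: 6 succinate imide, 7 propargyl bromide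
Product: 9 tert-butyl (3S)-3-[(4S)-4-benzyl-2-oxooxazolidine-3-carbonyl]hex-5-ynoate, via sodium enolate 8 (not isolated)
Conditions: NaN(SiMe3)2, THF, −78 °C; then 7, −78 to −40 °C
Reagents that add atoms: none
Why: Evans asymmetric alkylation: the chelated sodium (Z)-enolate of the imide is alkylated on the face opposite the benzyl group, which sets the future C4 of the tetrahydrofuran as (S).

**Step 4**
Reactants: 9 alkylated imide
Product: 10 tert-butyl (3S)-3-(hydroxymethyl)hex-5-ynoate
Conditions: LiBH4, H2O (1 equiv), Et2O, 0 °C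
Reagents that add atoms: none
Why: Reductive cleavage of the imide carbonyl by LiBH4 should give the primary alcohol and return the auxiliary, while the tert-butyl ester and the alkyne are not reduced.

**Step 5**
Reactants: 10 hydroxy ester
Product: 11 (4S)-4-(prop-2-yn-1-yl)oxolan-2-one
Conditions: CF3CO2H, CH2Cl2, rt
Reagents that add atoms: none
Why: Acidolysis of the tert-butyl ester and spontaneous γ-lactonisation; the stereocentre is not at a reacting atom.

**Step 6**
Reactants: 11 lactone, 2 silylated isovanillin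
Product: 13 (3R,4S)-3-{hydroxy[4-methoxy-3-(triisopropylsilyloxy)phenyl]methyl}-4-(prop-2-yn-1-yl)oxolan-2-one as both carbinol epimers, via lithium enolate 12 (not isolated)
Conditions: LiN(SiMe3)2, THF, −78 °C; then 2, −78 °C; aq NH4Cl
Reagents that add atoms: none
Why: Lithium enolate aldol addition of a β-substituted γ-butyrolactone (the classical lignan lactone aldol): the amide base removes the lactone α-proton, which is more acidic than the alkyne C–H, and the aldehyde adds anti to the C4 propargyl group to give the 3,4-trans lactone (sets C3), while the carbinol centre forms as a mixture that is erased in step 8.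

**Step 7**
Reactants: 13 aldol lactone
Product: 14 (2S,3S)-2-{hydroxy[4-methoxy-3-(triisopropylsilyloxy)phenyl]methyl}-3-(prop-2-yn-1-yl)butane-1,4-diol as both carbinol epimers
Conditions: LiAlH4, THF, 0 °C
Reagents that add atoms: none
Why: Hydride reduction of the lactone to the 1,4-diol at 0 °C, as in standard lignan triol preparations, touches neither stereocentre, the alkyne nor the aryl silyl ether.

**Step 8**
Reactants: 14 triol
Product: 15 {(2R,3S,4S)-2-[4-methoxy-3-(triisopropylsilyloxy)phenyl]-4-(prop-2-yn-1-yl)oxolan-3-yl}methanol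
Conditions: camphorsulfonic acid (0.1 equiv), CH2Cl2, 0 °C to rt
Reagents that add atoms: none
Why: Acid-catalysed benzylic cycloetherification (SN1): the p-methoxybenzylic cation from either carbinol epimer is captured in a five-membered closure by the hydroxymethyl oxygen on the propargyl-bearing carbon (the other hydroxyl could only form an oxetane), and the reversible closure should place the aryl group trans to the neighbouring CH2OH, setting C2 as (R) and giving the 2,3-trans-3,4-cis ring.

**Step 9**
Reactants: 15 tetrahydrofuran alcohol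
Product: 16 (2R,3S,4S)-3-[(tert-butyldimethylsilyloxy)methyl]-2-[4-methoxy-3-(triisopropylsilyloxy)phenyl]-4-(prop-2-yn-1-yl)oxolane
Conditions: TBSCl, imidazole, DMF, rt
Reagents that add atoms: tert-butylchlorodimethylsilane CC(C)(C)[Si](C)(C)Cl
Why: Standard silylation of the one free primary alcohol, needed because ketenes acylate hydroxyl groups.

**Step 10**
Reactants: 16 propargyl tetrahydrofuran, 17 trichloroacetyl chloride
Product: 18 4,4-dichloro-3-({(2R,3S,4S)-3-[(tert-butyldimethylsilyloxy)methyl]-2-[4-methoxy-3-(triisopropylsilyloxy)phenyl]oxolan-4-yl}methyl)cyclobut-2-en-1-one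
Conditions: Zn(Cu), 17 (slow addition), Et2O/DME, rt to reflux
Reagents that add atoms: none
Why: [2+2] Cycloaddition of dichloroketene (made in the flask by zinc dechlorination of 17) to a terminal alkyne, in which the ketene carbonyl carbon bonds to the terminal CH to give the 3-substituted 4,4-dichlorocyclobutenone; DME ties up ZnCl2.

**Step 11**
Reactants: 18 dichlorocyclobutenone
Product: 19 3-({(2R,3S,4S)-3-[(tert-butyldimethylsilyloxy)methyl]-2-[4-methoxy-3-(triisopropylsilyloxy)phenyl]oxolan-4-yl}methyl)cyclobut-2-en-1-one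
Conditions: Zn dust, AcOH, Me2NCH2CH2NMe2, EtOH, 0 °C to rt
Reagents that add atoms: none
Why: Reductive dechlorination of an α,α-dichloroketone by zinc in buffered acetic acid is the standard route from dichloroketene adducts to 3-alkylcyclobutenones and is mild enough for the silyl ethers and the benzylic ether.

**Step 12**
Reactants: 20 vanillin
Product: 21 3-methoxy-4-(triisopropylsilyloxy)benzaldehyde
Conditions: TIPSCl, imidazole, DMF, rt
Reagents that add atoms: chlorotriisopropylsilane CC(C)[Si](Cl)(C(C)C)C(C)C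
Why: Standard phenol silylation, with the same robust TIPS group as in step 1.

**Step 13**
Reactants: 3 (S)-4-benzyloxazolidin-2-one, 22 (E)-but-2-enoic anhydride
Product: 23 (4S)-4-benzyl-3-[(E)-but-2-enoyl]oxazolidin-2-one
Conditions: 22, LiCl, Et3N, THF, rt
Reagents that add atoms: none
Why: N-Acylation of the oxazolidinone by an anhydride under LiCl/Et3N activation should give the (E)-crotonyl imide without strong base.

**Step 14**
Reactants: 23 crotonyl imide, 21 silylated vanillin
Product: 25 (4S)-4-benzyl-3-{(2S,3S)-2-ethenyl-3-hydroxy-3-[3-methoxy-4-(triisopropylsilyloxy)phenyl]propanoyl}oxazolidin-2-one, via boron dienolate 24 (not isolated)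
Conditions: Bu2BOTf, Et3N, CH2Cl2, −78 to 0 °C; then 21, −78 to 0 °C; then pH 7 buffer, MeOH, H2O2, 0 °C
Reagents that add atoms: none
Why: Evans boron aldol reaction of the crotonyl-imide dienolate: the (Z)-dienolate reacts at its α-carbon through a chair Zimmerman–Traxler transition state on the face dictated by the auxiliary, giving the syn α-vinyl aldol and so setting the future C3' (and, provisionally, C2').

**Step 15**
Reactants: 25 aldol imide
Product: 26 (1S,2R)-2-ethenyl-1-[3-methoxy-4-(triisopropylsilyloxy)phenyl]propane-1,3-diol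
Conditions: LiBH4, H2O (1 equiv), Et2O, 0 °C
Reagents that add atoms: none
Why: Reductive removal of the auxiliary by LiBH4 turns the imide carbonyl into the C3' hydroxymethyl group without touching the two stereocentres or the vinyl group.

**Step 16**
Reactants: 26 diol
Product: 27 (3R,4S)-4-(tert-butyldimethylsilyloxy)-3-[(tert-butyldimethylsilyloxy)methyl]-4-[3-methoxy-4-(triisopropylsilyloxy)phenyl]but-1-ene
Conditions: TBSOTf, 2,6-lutidine, CH2Cl2, −78 to 0 °C
Reagents that add atoms: tert-butyldimethylsilyl triflate CC(C)(C)[Si](C)(C)OS(=O)(=O)C(F)(F)F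
Why: Silylation of both hydroxyl groups with the silyl triflate and a hindered base, which is fast enough for the secondary benzylic alcohol.

**Step 17**
Reactants: 27 bis-silyl ether
Product: 29 (2R,3S)-3-(tert-butyldimethylsilyloxy)-2-[(tert-butyldimethylsilyloxy)methyl]-3-[3-methoxy-4-(triisopropylsilyloxy)phenyl]propanal, via diol 28 (not isolated)
Conditions: OsO4 (cat.), NaIO4, 2,6-lutidine, dioxane/H2O, rt
Reagents that add atoms: sodium periodate [Na+].[O-]I(=O)(=O)=O
Why: Lemieux–Johnson cleavage (catalytic dihydroxylation, then periodate glycol cleavage) of the terminal alkene under lutidine buffering should give the α-branched aldehyde without epimerisation and without the arene oxidation that ozone could cause.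

**Step 18**
Reactants: 29 aldehyde
Product: 30 (3R,4S)-4-(tert-butyldimethylsilyloxy)-3-[(tert-butyldimethylsilyloxy)methyl]-4-[3-methoxy-4-(triisopropylsilyloxy)phenyl]but-1-yne
Conditions: Me3SiCHN2, n-BuLi, THF, −78 °C; then 29, −78 °C to rt
Reagents that add atoms: (trimethylsilyl)diazomethane C[Si](C)(C)C=[N+]=[N-]
Why: Colvin one-carbon homologation (addition of lithiated silyldiazomethane, Peterson elimination, loss of N2 and 1,2-hydrogen shift of the alkylidene carbene) is aprotic and cold, so the α-stereocentre and the aryl silyl ether should survive where methanolic carbonate would endanger them.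

**Step 19**
Reactants: 30 terminal alkyne
Product: 33 (3R,4S)-4-(tert-butyldimethylsilyloxy)-3-[(tert-butyldimethylsilyloxy)methyl]-4-[3-methoxy-4-(triisopropylsilyloxy)phenyl]-1-(triisopropylsilyloxy)but-1-yne, via lithium acetylide 31 (not isolated), via lithium ynolate 32 (not isolated)
Conditions: LiN(SiMe3)2, THF, −78 to 0 °C; then LiOOt-Bu (from t-BuOOH and LiN(SiMe3)2), THF, −78 to 0 °C; then TIPSOTf, −78 to 0 °C
Reagents that add atoms: tert-butyl hydroperoxide CC(C)(C)OO; triisopropylsilyl triflate CC(C)[Si](OS(=O)(=O)C(F)(F)F)(C(C)C)C(C)C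
Why: Julia oxidation of a lithium acetylide by lithium tert-butylperoxide to the ynolate, followed by O-silylation with the bulky silyl triflate, is the established route from terminal alkynes to triisopropylsiloxyalkynes and does not touch the propargylic stereocentre.

**Step 20**
Reactants: 19 cyclobutenone, 33 siloxyalkyne
Product: 38 2-{(1S,2R)-1,3-bis(tert-butyldimethylsilyloxy)-1-[3-methoxy-4-(triisopropylsilyloxy)phenyl]propan-2-yl}-5-({(2R,3S,4S)-3-[(tert-butyldimethylsilyloxy)methyl]-2-[4-methoxy-3-(triisopropylsilyloxy)phenyl]oxolan-4-yl}methyl)-3-(triisopropylsilyloxy)phenol, via vinylketene 34 (not isolated), via vinylcyclobutenone 35 (not isolated), via dienylketene 36 (not isolated), via cyclohexadienone 37 (not isolated)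
Conditions: 33 (1.3 equiv), toluene, 80 °C, then 110 °C
Reagents that add atoms: none
Why: Heating opens 19 by four-electron electrocyclic cleavage to vinylketene 34, whose carbonyl carbon adds to the oxygen-remote carbon of 33 in a [2+2] step (forming C4'–C3a' and C7a'–C7'); the resulting 4-alkenyl-3-siloxycyclobutenone 35 opens again to dienylketene 36, which closes by six-electron electrocyclisation (C4'–C5') to cyclohexadienone 37 and enolises to the phenol. The closest known reaction is the cyclobutenone–siloxyalkyne benzannulation (Danheiser benzannulation), which gives 2-alkylresorcinol mono-silyl ethers from 3-alkylcyclobutenones and α-branched siloxyalkynes. The one ring formed, the central benzene ring, is closed intramolecularly in the six-electron electrocyclisation of 36 after the two intermolecular bonds have been made, and tautomerisation makes the closure irreversible. No stereocentre is created; the five existing ones are not at reacting atoms and the medium is neutral and aprotic, and C2' is re-set in step 23 in any case. The step needs only regioselectivity, which the polarisation of the siloxyalkyne secures (its carbon bearing C3' is nucleophilic towards the ketene carbonyl carbon), so that C3' lands between the two oxygens and the ketene oxygen (free OH on C4') is distinguished from the alkyne oxygen (OTIPS on C7a').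

**Step 21**
Reactants: 38 phenol
Product: 39 methyl ether of 38 at the C4' oxygen
Conditions: MeI, K2CO3, acetone, 40 °C
Reagents that add atoms: iodomethane CI
Why: Williamson methylation of the only free hydroxyl group fixes which of the two resorcinol oxygens becomes the methyl ether; the TIPS aryl ethers should tolerate carbonate in acetone.

**Step 22**
Reactants: 39 hexasilyl ether
Product: 40 hexaol (three phenols, two primary alcohols, one benzylic alcohol)
Conditions: Bu4NF, AcOH, THF, 0 °C to rt
Reagents that add atoms: none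
Why: Fluoride cleavage of all three aryl TIPS and three alkyl TBS ethers, buffered with acetic acid so that the phenoxides formed are not left in a strongly basic medium.

**Step 23**
Reactants: 40 hexaol
Product: 42 target, via quinone methide 41 (not isolated)
Conditions: camphorsulfonic acid (0.1 equiv), MeCN (dilute), 0 °C to rt
Reagents that add atoms: none
Why: Acid-catalysed dehydration of the p-hydroxybenzylic alcohol gives p-quinone methide 41, which is captured 5-exo-trig by the C7a' phenol (phenylcoumaran closure of lignan chemistry); the closure is reversible through 41 and should settle on the trans-2',3' ring, which sets C2' as (S) against the fixed (3'R) centre, while the p-methoxybenzylic C2–O bond of the tetrahydrofuran has no quinone methide pathway and should be left alone at this acidity.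

**Compound list**
1 | isovanillin (3-hydroxy-4-methoxybenzaldehyde) | COc1ccc(C=O)cc1O | starting material
2 | 4-methoxy-3-(triisopropylsilyloxy)benzaldehyde | COc1ccc(C=O)cc1O[Si](C(C)C)(C(C)C)C(C)C | intermediate
3 | (S)-4-benzyloxazolidin-2-one | O=C1N[C@@H](Cc2ccccc2)CO1 | starting material
4 | 4-tert-butoxy-4-oxobutanoic acid | CC(C)(C)OC(=O)CCC(=O)O | starting material
5 | tert-butyl 4-oxo-4-(pivaloyloxy)butanoate (mixed pivalic anhydride, formed in the flask) | CC(C)(C)OC(=O)CCC(=O)OC(=O)C(C)(C)C | intermediate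
6 | tert-butyl 4-[(4S)-4-benzyl-2-oxooxazolidin-3-yl]-4-oxobutanoate | CC(C)(C)OC(=O)CCC(=O)N1[C@@H](Cc2ccccc2)COC1=O | intermediate
7 | propargyl bromide (3-bromoprop-1-yne) | C#CCBr | starting material
8 | sodium (Z)-enolate of 6 (formed in the flask) | [Na+].[O-]/C(=C\CC(=O)OC(C)(C)C)N1[C@@H](Cc2ccccc2)COC1=O | intermediate
9 | tert-butyl (3S)-3-[(4S)-4-benzyl-2-oxooxazolidine-3-carbonyl]hex-5-ynoate | C#CC[C@@H](CC(=O)OC(C)(C)C)C(=O)N1[C@@H](Cc2ccccc2)COC1=O | intermediate
10 | tert-butyl (3S)-3-(hydroxymethyl)hex-5-ynoate | C#CC[C@@H](CC(=O)OC(C)(C)C)CO | intermediate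
11 | (4S)-4-(prop-2-yn-1-yl)oxolan-2-one | C#CC[C@H]1CC(=O)OC1 | intermediate
12 | lithium enolate of 11 (formed in the flask) | C#CC[C@H]1C=C([O-])OC1.[Li+] | intermediate
13 | (3R,4S)-3-{hydroxy[4-methoxy-3-(triisopropylsilyloxy)phenyl]methyl}-4-(prop-2-yn-1-yl)oxolan-2-one, both carbinol epimers | C#CC[C@@H]1COC(=O)[C@H]1C(O)c1ccc(OC)c(O[Si](C(C)C)(C(C)C)C(C)C)c1 | intermediate
14 | (2S,3S)-2-{hydroxy[4-methoxy-3-(triisopropylsilyloxy)phenyl]methyl}-3-(prop-2-yn-1-yl)butane-1,4-diol, both carbinol epimers | C#CC[C@H](CO)[C@@H](CO)C(O)c1ccc(OC)c(O[Si](C(C)C)(C(C)C)C(C)C)c1 | intermediate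
15 | {(2R,3S,4S)-2-[4-methoxy-3-(triisopropylsilyloxy)phenyl]-4-(prop-2-yn-1-yl)oxolan-3-yl}methanol | COc1ccc([C@@H]2OC[C@@H](CC#C)[C@H]2CO)cc1O[Si](C(C)C)(C(C)C)C(C)C | intermediate
16 | (2R,3S,4S)-3-[(tert-butyldimethylsilyloxy)methyl]-2-[4-methoxy-3-(triisopropylsilyloxy)phenyl]-4-(prop-2-yn-1-yl)oxolane | COc1ccc([C@@H]2OC[C@@H](CC#C)[C@H]2CO[Si](C)(C)C(C)(C)C)cc1O[Si](C(C)C)(C(C)C)C(C)C | intermediate
17 | trichloroacetyl chloride | ClC(Cl)(Cl)C(Cl)=O | starting material
18 | 4,4-dichloro-3-({(2R,3S,4S)-3-[(tert-butyldimethylsilyloxy)methyl]-2-[4-methoxy-3-(triisopropylsilyloxy)phenyl]oxolan-4-yl}methyl)cyclobut-2-en-1-one | COc1ccc([C@@H]2OC[C@@H](CC3=CC(=O)C3(Cl)Cl)[C@H]2CO[Si](C)(C)C(C)(C)C)cc1O[Si](C(C)C)(C(C)C)C(C)C | intermediate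
19 | 3-({(2R,3S,4S)-3-[(tert-butyldimethylsilyloxy)methyl]-2-[4-methoxy-3-(triisopropylsilyloxy)phenyl]oxolan-4-yl}methyl)cyclobut-2-en-1-one | COc1ccc([C@@H]2OC[C@@H](CC3=CC(=O)C3)[C@H]2CO[Si](C)(C)C(C)(C)C)cc1O[Si](C(C)C)(C(C)C)C(C)C | intermediate
20 | vanillin (4-hydroxy-3-methoxybenzaldehyde) | COc1cc(C=O)ccc1O | starting material
21 | 3-methoxy-4-(triisopropylsilyloxy)benzaldehyde | COc1cc(C=O)ccc1O[Si](C(C)C)(C(C)C)C(C)C | intermediate
22 | (E)-but-2-enoic anhydride (crotonic anhydride) | C/C=C/C(=O)OC(=O)/C=C/C | starting material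
23 | (4S)-4-benzyl-3-[(E)-but-2-enoyl]oxazolidin-2-one | C/C=C/C(=O)N1[C@@H](Cc2ccccc2)COC1=O | intermediate
24 | dibutylboron (Z)-dienolate of 23 (formed in the flask) | C=C/C=C(\OB(CCCC)CCCC)N1[C@@H](Cc2ccccc2)COC1=O | intermediate
25 | (4S)-4-benzyl-3-{(2S,3S)-2-ethenyl-3-hydroxy-3-[3-methoxy-4-(triisopropylsilyloxy)phenyl]propanoyl}oxazolidin-2-one | C=C[C@@H]([C@H](O)c1ccc(O[Si](C(C)C)(C(C)C)C(C)C)c(OC)c1)C(=O)N1[C@@H](Cc2ccccc2)COC1=O | intermediate
26 | (1S,2R)-2-ethenyl-1-[3-methoxy-4-(triisopropylsilyloxy)phenyl]propane-1,3-diol | C=C[C@@H]([C@H](O)c1ccc(O[Si](C(C)C)(C(C)C)C(C)C)c(OC)c1)CO | intermediate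
27 | (3R,4S)-4-(tert-butyldimethylsilyloxy)-3-[(tert-butyldimethylsilyloxy)methyl]-4-[3-methoxy-4-(triisopropylsilyloxy)phenyl]but-1-ene | C=C[C@@H]([C@H](O[Si](C)(C)C(C)(C)C)c1ccc(O[Si](C(C)C)(C(C)C)C(C)C)c(OC)c1)CO[Si](C)(C)C(C)(C)C | intermediate
28 | 1,2-diol from dihydroxylation of 27, both epimers at the new carbinol (formed in the flask) | OCC(O)[C@@H]([C@H](O[Si](C)(C)C(C)(C)C)c1ccc(O[Si](C(C)C)(C(C)C)C(C)C)c(OC)c1)CO[Si](C)(C)C(C)(C)C | intermediate
29 | (2R,3S)-3-(tert-butyldimethylsilyloxy)-2-[(tert-butyldimethylsilyloxy)methyl]-3-[3-methoxy-4-(triisopropylsilyloxy)phenyl]propanal | O=C[C@@H]([C@H](O[Si](C)(C)C(C)(C)C)c1ccc(O[Si](C(C)C)(C(C)C)C(C)C)c(OC)c1)CO[Si](C)(C)C(C)(C)C | intermediate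
30 | (3R,4S)-4-(tert-butyldimethylsilyloxy)-3-[(tert-butyldimethylsilyloxy)methyl]-4-[3-methoxy-4-(triisopropylsilyloxy)phenyl]but-1-yne | C#C[C@@H]([C@H](O[Si](C)(C)C(C)(C)C)c1ccc(O[Si](C(C)C)(C(C)C)C(C)C)c(OC)c1)CO[Si](C)(C)C(C)(C)C | intermediate
31 | lithium acetylide of 30 (formed in the flask) | [Li]C#C[C@@H]([C@H](O[Si](C)(C)C(C)(C)C)c1ccc(O[Si](C(C)C)(C(C)C)C(C)C)c(OC)c1)CO[Si](C)(C)C(C)(C)C | intermediate
32 | lithium ynolate from 31 (formed in the flask) | [Li+].[O-]C#C[C@@H]([C@H](O[Si](C)(C)C(C)(C)C)c1ccc(O[Si](C(C)C)(C(C)C)C(C)C)c(OC)c1)CO[Si](C)(C)C(C)(C)C | intermediate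
33 | (3R,4S)-4-(tert-butyldimethylsilyloxy)-3-[(tert-butyldimethylsilyloxy)methyl]-4-[3-methoxy-4-(triisopropylsilyloxy)phenyl]-1-(triisopropylsilyloxy)but-1-yne | CC(C)[Si](C(C)C)(C(C)C)OC#C[C@@H]([C@H](O[Si](C)(C)C(C)(C)C)c1ccc(O[Si](C(C)C)(C(C)C)C(C)C)c(OC)c1)CO[Si](C)(C)C(C)(C)C | intermediate
34 | vinylketene: 3-methylidene-4-(oxolan-4-yl)but-1-en-1-one carrying the substituents of 19 (formed in the flask) | COc1ccc([C@@H]2OC[C@@H](CC(=C)C=C=O)[C@H]2CO[Si](C)(C)C(C)(C)C)cc1O[Si](C(C)C)(C(C)C)C(C)C | intermediate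
35 | 4-alkenyl-3-(triisopropylsilyloxy)cyclobut-2-en-1-one from [2+2] addition of 34 to 33, both epimers at the ring CH (formed in the flask) | COc1ccc([C@@H]2OC[C@@H](CC(=C)C3C(=O)C([C@@H]([C@H](O[Si](C)(C)C(C)(C)C)c4ccc(O[Si](C(C)C)(C(C)C)C(C)C)c(OC)c4)CO[Si](C)(C)C(C)(C)C)=C3O[Si](C(C)C)(C(C)C)C(C)C)[C@H]2CO[Si](C)(C)C(C)(C)C)cc1O[Si](C(C)C)(C(C)C)C(C)C | intermediate
36 | dienylketene from ring opening of 35 (formed in the flask) | COc1ccc([C@@H]2OC[C@@H](CC(=C)/C=C(/O[Si](C(C)C)(C(C)C)C(C)C)C(=C=O)[C@@H]([C@H](O[Si](C)(C)C(C)(C)C)c3ccc(O[Si](C(C)C)(C(C)C)C(C)C)c(OC)c3)CO[Si](C)(C)C(C)(C)C)[C@H]2CO[Si](C)(C)C(C)(C)C)cc1O[Si](C(C)C)(C(C)C)C(C)C | intermediate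
37 | cyclohexa-2,4-dien-1-one from electrocyclisation of 36 (formed in the flask) | COc1ccc([C@@H]2OC[C@@H](CC3=CC(O[Si](C(C)C)(C(C)C)C(C)C)=C([C@@H]([C@H](O[Si](C)(C)C(C)(C)C)c4ccc(O[Si](C(C)C)(C(C)C)C(C)C)c(OC)c4)CO[Si](C)(C)C(C)(C)C)C(=O)C3)[C@H]2CO[Si](C)(C)C(C)(C)C)cc1O[Si](C(C)C)(C(C)C)C(C)C | intermediate
38 | resorcinol mono-TIPS ether: 2-{(1S,2R)-1,3-bis(tert-butyldimethylsilyloxy)-1-[3-methoxy-4-(triisopropylsilyloxy)phenyl]propan-2-yl}-5-({(2R,3S,4S)-3-[(tert-butyldimethylsilyloxy)methyl]-2-[4-methoxy-3-(triisopropylsilyloxy)phenyl]oxolan-4-yl}methyl)-3-(triisopropylsilyloxy)phenol | COc1ccc([C@@H]2OC[C@@H](Cc3cc(O)c([C@@H]([C@H](O[Si](C)(C)C(C)(C)C)c4ccc(O[Si](C(C)C)(C(C)C)C(C)C)c(OC)c4)CO[Si](C)(C)C(C)(C)C)c(O[Si](C(C)C)(C(C)C)C(C)C)c3)[C@H]2CO[Si](C)(C)C(C)(C)C)cc1O[Si](C(C)C)(C(C)C)C(C)C | intermediate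
39 | methyl ether of 38 at the C4' oxygen | COc1ccc([C@@H]2OC[C@@H](Cc3cc(OC)c([C@@H]([C@H](O[Si](C)(C)C(C)(C)C)c4ccc(O[Si](C(C)C)(C(C)C)C(C)C)c(OC)c4)CO[Si](C)(C)C(C)(C)C)c(O[Si](C(C)C)(C(C)C)C(C)C)c3)[C@H]2CO[Si](C)(C)C(C)(C)C)cc1O[Si](C(C)C)(C(C)C)C(C)C | intermediate
40 | hexaol: fully desilylated 39 with (1'S,2'R)-1,3-dihydroxy-1-(4-hydroxy-3-methoxyphenyl)propan-2-yl side chain and free C7a' phenol | COc1ccc([C@@H]2OC[C@@H](Cc3cc(OC)c([C@@H]([C@H](O)c4ccc(O)c(OC)c4)CO)c(O)c3)[C@H]2CO)cc1O | intermediate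
41 | p-quinone methide from dehydration of 40, methide geometry open (formed in the flask) | COc1ccc([C@@H]2OC[C@@H](Cc3cc(OC)c([C@@H](C=C4C=CC(=O)C(OC)=C4)CO)c(O)c3)[C@H]2CO)cc1O | intermediate
42 | CNP0242386.1 | COc1ccc([C@@H]2OC[C@@H](Cc3cc(OC)c4c(c3)O[C@H](c3ccc(O)c(OC)c3)[C@H]4CO)[C@H]2CO)cc1O | target

**Step count and risks**
Total steps: 23. Longest linear sequence: 14 steps (steps 2–11, then 20–23, counted from 4-tert-butoxy-4-oxobutanoic acid).

Steps most likely to fail:

1. Step 20 (benzannulation). The vinylketene is present while the phenol is being formed, so O-acylation of the new phenol by the ketene and ketene oligomerisation may outrun the slow [2+2] addition to the α-branched siloxyalkyne. The fallback sets out from 19 and comes back to the route at 35, which then goes on to 38. 19 is heated in wet dioxane (90 °C) so that ketene 34 is captured by water as the β,γ-unsaturated 3-methylidene acid F1. 1-Chloro-N,N,2-trimethylprop-1-en-1-amine (CH2Cl2, 0 °C) converts it under neutral conditions into the acid chloride F2. Slow addition of F2 to 33 and Et3N (toluene, 0 °C to rt) regenerates 34 by dehydrochlorination in the presence of excess alkyne and should stop at vinylcyclobutenone 35 (ketene–siloxyalkyne [2+2] addition at room temperature). 35 is isolated and then heated alone (toluene, 110 °C) to 38 through 36 and 37, with no ketene left to acylate the phenol.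

2. Step 10 (dichloroketene addition). ZnCl2 together with the acid chloride may cleave the p-methoxybenzylic C2–O bond of the tetrahydrofuran acylatively or strip silyl ethers, and the dichlorocyclobutenone may isomerise by chlorine shift before it is reduced. The fallback sets out from 16 and comes back at 19, bypassing 18 and step 11. It is a keteniminium [2+2] cycloaddition: N,N-dimethylacetamide, Tf2O and 2,4,6-collidine (ClCH2CH2Cl, reflux) generate the N,N-dimethylketeniminium triflate, which adds to the terminal alkyne of 16 with the same regiochemistry to give the cyclobutenyliminium triflate F3. Hydrolysis with aqueous NaHCO3 gives 19 directly, without zinc salts, acid chloride or reductive dechlorination.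

3. Step 19 (siloxyalkyne formation). Oxidation of the hindered acetylide may be incomplete, the ynolate may be silylated on carbon, and the siloxyalkyne may hydrolyse on isolation. The fallback sets out from 29 and comes back at ynolate 32, which is silylated to 33 as before. It is a Kowalski ester homologation: Pinnick oxidation of 29 (NaClO2, NaH2PO4, 2-methylbut-2-ene, t-BuOH/H2O) gives the carboxylic acid F4, and Me3SiCHN2 in MeOH/toluene gives the methyl ester F5. LiCHBr2 (from CH2Br2 and lithium 2,2,6,6-tetramethylpiperidide, THF, −78 °C) adds to F5 and, after LiN(SiMe3)2, leaves the dibromo enolate F6. n-BuLi (−78 °C to rt) then effects bromine–lithium exchange and 1,2-shift of the C3' carbon to the carbenoid centre with retention, which gives 32.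

**Further compounds**
F1 | step 20 | 3-methylidene-4-{(2R,3S,4S)-3-[(tert-butyldimethylsilyloxy)methyl]-2-[4-methoxy-3-(triisopropylsilyloxy)phenyl]oxolan-4-yl}butanoic acid | COc1ccc([C@@H]2OC[C@@H](CC(=C)CC(=O)O)[C@H]2CO[Si](C)(C)C(C)(C)C)cc1O[Si](C(C)C)(C(C)C)C(C)C
F2 | step 20 | acid chloride of F1 | COc1ccc([C@@H]2OC[C@@H](CC(=C)CC(=O)Cl)[C@H]2CO[Si](C)(C)C(C)(C)C)cc1O[Si](C(C)C)(C(C)C)C(C)C
F3 | step 10 | N,N-dimethylcyclobut-2-en-1-iminium triflate carrying the oxolan-4-ylmethyl group of 19 at C3 | COc1ccc([C@@H]2OC[C@@H](CC3=CC(=[N+](C)C)C3)[C@H]2CO[Si](C)(C)C(C)(C)C)cc1O[Si](C(C)C)(C(C)C)C(C)C.[O-]S(=O)(=O)C(F)(F)F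
F4 | step 19 | (2R,3S)-3-(tert-butyldimethylsilyloxy)-2-[(tert-butyldimethylsilyloxy)methyl]-3-[3-methoxy-4-(triisopropylsilyloxy)phenyl]propanoic acid | OC(=O)[C@@H]([C@H](O[Si](C)(C)C(C)(C)C)c1ccc(O[Si](C(C)C)(C(C)C)C(C)C)c(OC)c1)CO[Si](C)(C)C(C)(C)C
F5 | step 19 | methyl ester of F4 | COC(=O)[C@@H]([C@H](O[Si](C)(C)C(C)(C)C)c1ccc(O[Si](C(C)C)(C(C)C)C(C)C)c(OC)c1)CO[Si](C)(C)C(C)(C)C
F6 | step 19 | lithium enolate of the dibromomethyl ketone from F5 | [Li+].[O-]C(=C(Br)Br)[C@@H]([C@H](O[Si](C)(C)C(C)(C)C)c1ccc(O[Si](C(C)C)(C(C)C)C(C)C)c(OC)c1)CO[Si](C)(C)C(C)(C)C
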